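**Retrosynthetic overview**

1. Kazinol H is reached from its bis-TBS ether 22 by fluoride desilylation (step 13).
2. The strategy rests on the dihydropyran ring of the flavan (O1, C2, C3, C4, C4a, C8a), whose only stereocentre, C2, carries the B-ring aryl. It is cut at O1–C2 and C3–C4 into an A-ring o-quinone methide (O1–C8a–C4a–C4) and a B-ring styrene (C2–C3), joined by a chiral-acid-catalysed inverse-demand oxa-[4+2].
3. A half (9): 2,4-dihydroxybenzaldehyde, O4-prenylation, O2-MOM masking, aromatic Claisen shift (C6 1,1-dimethylallyl), O7 silylation, MOM removal, reduction.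
4. B half (20): 2-bromo-4,5-dihydroxybenzaldehyde, O4 propargyl ether, silylation, thermal chromene annulation, Stille prenylation, Wittig methylenation.
5. Ring order: both benzene rings are bought; the dimethylpyran ring of the B half forms in step 9; the flavan dihydropyran ring forms last, in step 12.

Key step: step 12

Assumption: the sense of induction of the chiral acid with this substrate pair cannot be derived from first principles; the enantiomer of the acid that gives the (2S)-cycloadduct in step 12 is to be chosen by trial.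

**A half**

Step 1
Reactants: 1 2,4-dihydroxybenzaldehyde; 2 prenyl bromide
Product: 3 2-hydroxy-4-[(3-methylbut-2-en-1-yl)oxy]benzaldehyde
Conditions: K2CO3 (1.05 equiv), acetone, 50 °C
Reagents that add atoms: none
Why: Williamson etherification; the 2-OH is held in a hydrogen bond to the formyl group, so one equivalent of mild base should alkylate only the free, more acidic 4-OH.

Step 2
Reactants: 3 2-hydroxy-4-[(3-methylbut-2-en-1-yl)oxy]benzaldehyde
Product: 4 2-(methoxymethoxy)-4-[(3-methylbut-2-en-1-yl)oxy]benzaldehyde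
Conditions: MOMCl, i-Pr2NEt, DMAP (cat.), CH2Cl2, 0 °C → rt
Reagents that add atoms: chloromethyl methyl ether, COCCl
Why: MOM acetal protection of the phenol; removing the O–H···O=C chelate removes the bond fixation that would otherwise steer the coming Claisen shift to C3, between the two oxygens.

Step 3
Reactants: 4 2-(methoxymethoxy)-4-[(3-methylbut-2-en-1-yl)oxy]benzaldehyde
Product: 6 4-hydroxy-2-(methoxymethoxy)-5-(2-methylbut-3-en-2-yl)benzaldehyde, via ortho-dienone 5 (not isolated)
Conditions: PhNEt2, 190 °C, sealed tube, short reaction time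
Reagents that add atoms: none
Why: Aromatic Claisen rearrangement ([3,3]) with allyl inversion, then tautomerisation of the dienone; with O2 alkylated, the new quaternary carbon should form at the less hindered C5 (para to the O2 donor) and not at C3 flanked by two oxygens, as is usual for 2-alkoxy-4-prenyloxy aryl carbonyl compounds.

Step 4
Reactants: 6 4-hydroxy-2-(methoxymethoxy)-5-(2-methylbut-3-en-2-yl)benzaldehyde
Product: 7 4-[(tert-butyldimethylsilyl)oxy]-2-(methoxymethoxy)-5-(2-methylbut-3-en-2-yl)benzaldehyde
Conditions: TBSCl, imidazole, DMAP (cat.), DMF, rt → 40 °C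
Reagents that add atoms: tert-butyldimethylsilyl chloride, CC(C)(C)[Si](C)(C)Cl
Why: Silyl ether formation on the only free phenol; ortho tert-alkyl phenols still accept TBS, and this ether later blocks p-quinone methide formation and ring closure of O7 onto the neighbouring alkene.

Step 5
Reactants: 7 4-[(tert-butyldimethylsilyl)oxy]-2-(methoxymethoxy)-5-(2-methylbut-3-en-2-yl)benzaldehyde
Product: 8 4-[(tert-butyldimethylsilyl)oxy]-2-hydroxy-5-(2-methylbut-3-en-2-yl)benzaldehyde
Conditions: conc. HCl (cat.), MeOH, 40 °C; NaHCO3 work-up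
Reagents that add atoms: none
Why: Acid-catalysed acetal exchange (MOM cleavage); the MOM ether ortho to the formyl group is the most acid-labile function because the released phenol is chelated, whereas the hindered aryl silyl ether on an electron-poor ring should tolerate dilute methanolic acid.

Step 6
Reactants: 8 4-[(tert-butyldimethylsilyl)oxy]-2-hydroxy-5-(2-methylbut-3-en-2-yl)benzaldehyde
Product: 9 5-[(tert-butyldimethylsilyl)oxy]-2-(hydroxymethyl)-4-(2-methylbut-3-en-2-yl)phenol
Conditions: NaBH4, THF–MeOH (10:1), 0 °C; pH 7 buffer work-up; Et3N-deactivated silica; used at once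
Reagents that add atoms: none
Why: Borohydride reduction of the aldehyde; low temperature and short contact should spare the hindered aryl silyl ether, and neutral handling keeps the electron-rich salicyl alcohol from ionising early.

**B half**

Step 7
Reactants: 10 2-bromo-4,5-dihydroxybenzaldehyde; 11 3-chloro-3-methylbut-1-yne
Product: 12 2-bromo-5-hydroxy-4-[(2-methylbut-3-yn-2-yl)oxy]benzaldehyde
Conditions: DBU (1.3 equiv), CuCl2·2H2O (1 mol%), MeCN, 0 °C, N2
Reagents that add atoms: none
Why: Copper-catalysed propargylic etherification of a phenoxide with a tertiary propargylic chloride; the 4-OH para to the formyl group is by far the more acidic, so the monoanion formed with one equivalent of base should be alkylated at O4 only.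

Step 8
Reactants: 12 2-bromo-5-hydroxy-4-[(2-methylbut-3-yn-2-yl)oxy]benzaldehyde
Product: 13 2-bromo-5-[(tert-butyldimethylsilyl)oxy]-4-[(2-methylbut-3-yn-2-yl)oxy]benzaldehyde
Conditions: TBSCl, imidazole, DMF, rt
Reagents that add atoms: tert-butyldimethylsilyl chloride, CC(C)(C)[Si](C)(C)Cl
Why: Silyl ether formation on the remaining phenol, which protects the catechol from oxidation during the thermal step and from C-alkylation in step 12.

Step 9
Reactants: 13 2-bromo-5-[(tert-butyldimethylsilyl)oxy]-4-[(2-methylbut-3-yn-2-yl)oxy]benzaldehyde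
Product: 17 5-bromo-8-[(tert-butyldimethylsilyl)oxy]-2,2-dimethyl-2H-chromene-6-carbaldehyde, via allenyl dienone 14 (not isolated), via ortho-allenylphenol 15 (not isolated), via oxatriene dienone 16 (not isolated)
Conditions: PhNEt2, 180 °C
Reagents that add atoms: none
Why: Propargyl Claisen rearrangement, enolisation, 1,5-hydrogen shift and oxa-6π electrocyclisation in one thermal cascade; C3 is the only ortho carbon that bears hydrogen, so the pyran ring can form only on the bromine side.

Step 10
Reactants: 17 5-bromo-8-[(tert-butyldimethylsilyl)oxy]-2,2-dimethyl-2H-chromene-6-carbaldehyde; 18 tributyl(3-methylbut-2-en-1-yl)stannane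
Product: 19 8-[(tert-butyldimethylsilyl)oxy]-2,2-dimethyl-5-(3-methylbut-2-en-1-yl)-2H-chromene-6-carbaldehyde
Conditions: Pd(PPh3)4 (10 mol%), DMF, 100 °C; tin removed on K2CO3-doped silica (no fluoride wash)
Reagents that add atoms: none
Why: Stille coupling; the ortho formyl group activates the C–Br bond for oxidative addition, the prenyl–palladium intermediate should reductively eliminate at its primary terminus to give the linear prenyl arene, and fluoride-free conditions keep the aryl silyl ether.

Step 11
Reactants: 19 8-[(tert-butyldimethylsilyl)oxy]-2,2-dimethyl-5-(3-methylbut-2-en-1-yl)-2H-chromene-6-carbaldehyde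
Product: 20 tert-butyl{[6-ethenyl-2,2-dimethyl-5-(3-methylbut-2-en-1-yl)-2H-chromen-8-yl]oxy}dimethylsilane
Conditions: Ph3PCH3Br (1.3 equiv), KOt-Bu (1.2 equiv), THF, 0 °C → rt
Reagents that add atoms: methyltriphenylphosphonium bromide, C[P+](c1ccccc1)(c1ccccc1)c1ccccc1.[Br-]
Why: Wittig methylenation of an aryl aldehyde with the unstabilised ylide; no enolisable position is present, and a slight deficit of base relative to the salt protects the aryl silyl ether.

**Union and completion**

Step 12
Reactants: 9 5-[(tert-butyldimethylsilyl)oxy]-2-(hydroxymethyl)-4-(2-methylbut-3-en-2-yl)phenol; 20 tert-butyl{[6-ethenyl-2,2-dimethyl-5-(3-methylbut-2-en-1-yl)-2H-chromen-8-yl]oxy}dimethylsilane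
Product: 22 (2S)-kazinol H bis(tert-butyldimethylsilyl) ether, via o-quinone methide 21 (not isolated)
Conditions: TRIP phosphoric acid (10 mol%, antipode chosen for the 2S configuration of 22), PhMe, 0 °C → rt; 9 added slowly to 20 (1.3 equiv) and the acid
Reagents that add atoms: none
Why: The acid protonates the benzylic hydroxyl of 9, water leaves with help from the para silyloxy and ortho hydroxy donors, and the o-quinone methide 21 stays hydrogen-bonded to the chiral phosphate; the terminal vinyl carbon of 20 then adds to the exocyclic methylene (C3–C4) while the quinone methide oxygen closes on the developing benzylic cation (O1–C2) in one asynchronous event. The closest known reaction type is the Brønsted-acid-catalysed inverse-electron-demand oxa-Diels–Alder reaction of o-quinone methides, generated in situ from 2-hydroxybenzyl alcohols, with vinylarenes. The dihydropyran ring (O1, C2, C3, C4, C4a, C8a) is closed by this [4+2] cycloaddition, the quinone methide supplying O1–C8a–C4a–C4 and the styrene C2–C3. C2 is the only new stereocentre and is set by the catalyst: the phosphate bound to the quinone methide should expose one enantiotopic face of the styrene to O1, so the choice of catalyst antipode fixes (S). Regiochemistry (aryl at C2) follows from stabilisation of positive charge at the benzylic carbon by the para pyran oxygen of the B ring, and chemoselectivity from the vinyl group being the most nucleophilic and least hindered of the four alkenes. The O7 silyl ether prevents p-quinone methide formation and cyclisation onto the 1,1-dimethylallyl group, and the B-ring silyl ether prevents C-alkylation of a free phenol.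

Step 13
Reactants: 22 (2S)-kazinol H bis(tert-butyldimethylsilyl) ether
Product: 23 kazinol H
Conditions: TBAF (2.5 equiv), AcOH (2.5 equiv), THF, 0 °C → rt
Reagents that add atoms: none
Why: Fluoride-induced desilylation of both aryl silyl ethers; acetic acid buffering keeps the medium near neutral, so the benzylic ether stereocentre C2, the chromene and the phenol next to the 1,1-dimethylallyl group should be left untouched.

**Compound list**

1 | 2,4-dihydroxybenzaldehyde | O=Cc1ccc(O)cc1O | starting material
2 | prenyl bromide (1-bromo-3-methylbut-2-ene) | CC(C)=CCBr | starting material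
3 | 2-hydroxy-4-[(3-methylbut-2-en-1-yl)oxy]benzaldehyde | O=Cc1ccc(OCC=C(C)C)cc1O | intermediate
4 | 2-(methoxymethoxy)-4-[(3-methylbut-2-en-1-yl)oxy]benzaldehyde | O=Cc1ccc(OCC=C(C)C)cc1OCOC | intermediate
5 | ortho-dienone: 4-formyl-3-(methoxymethoxy)-6-(2-methylbut-3-en-2-yl)cyclohexa-2,4-dien-1-one (racemic, not isolated) | O=CC1=CC(C(C)(C)C=C)C(=O)C=C1OCOC | intermediate
6 | 4-hydroxy-2-(methoxymethoxy)-5-(2-methylbut-3-en-2-yl)benzaldehyde | C=CC(C)(C)c1cc(C=O)c(OCOC)cc1O | intermediate
7 | 4-[(tert-butyldimethylsilyl)oxy]-2-(methoxymethoxy)-5-(2-methylbut-3-en-2-yl)benzaldehyde | C=CC(C)(C)c1cc(C=O)c(OCOC)cc1O[Si](C)(C)C(C)(C)C | intermediate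
8 | 4-[(tert-butyldimethylsilyl)oxy]-2-hydroxy-5-(2-methylbut-3-en-2-yl)benzaldehyde | C=CC(C)(C)c1cc(C=O)c(O)cc1O[Si](C)(C)C(C)(C)C | intermediate
9 | 5-[(tert-butyldimethylsilyl)oxy]-2-(hydroxymethyl)-4-(2-methylbut-3-en-2-yl)phenol | C=CC(C)(C)c1cc(CO)c(O)cc1O[Si](C)(C)C(C)(C)C | intermediate
10 | 2-bromo-4,5-dihydroxybenzaldehyde | O=Cc1cc(O)c(O)cc1Br | starting material
11 | 3-chloro-3-methylbut-1-yne | C#CC(C)(C)Cl | starting material
12 | 2-bromo-5-hydroxy-4-[(2-methylbut-3-yn-2-yl)oxy]benzaldehyde | O=Cc1cc(O)c(OC(C)(C)C#C)cc1Br | intermediate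
13 | 2-bromo-5-[(tert-butyldimethylsilyl)oxy]-4-[(2-methylbut-3-yn-2-yl)oxy]benzaldehyde | O=Cc1cc(O[Si](C)(C)C(C)(C)C)c(OC(C)(C)C#C)cc1Br | intermediate
14 | allenyl dienone: 2-bromo-5-[(tert-butyldimethylsilyl)oxy]-3-(3-methylbuta-1,2-dien-1-yl)-4-oxocyclohexa-1,5-diene-1-carbaldehyde (racemic, not isolated) | O=CC1=C(Br)C(C=C=C(C)C)C(=O)C(O[Si](C)(C)C(C)(C)C)=C1 | intermediate
15 | ortho-allenylphenol: 2-bromo-5-[(tert-butyldimethylsilyl)oxy]-4-hydroxy-3-(3-methylbuta-1,2-dien-1-yl)benzaldehyde (not isolated) | O=Cc1cc(O[Si](C)(C)C(C)(C)C)c(O)c(C=C=C(C)C)c1Br | intermediate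
16 | oxatriene dienone: 2-bromo-5-[(tert-butyldimethylsilyl)oxy]-3-(3-methylbut-2-en-1-ylidene)-4-oxocyclohexa-1,5-diene-1-carbaldehyde (not isolated) | O=CC1=C(Br)C(=CC=C(C)C)C(=O)C(O[Si](C)(C)C(C)(C)C)=C1 | intermediate
17 | 5-bromo-8-[(tert-butyldimethylsilyl)oxy]-2,2-dimethyl-2H-chromene-6-carbaldehyde | O=Cc1cc(O[Si](C)(C)C(C)(C)C)c2c(c1Br)C=CC(C)(C)O2 | intermediate
18 | tributyl(3-methylbut-2-en-1-yl)stannane | CCCC[Sn](CCCC)(CCCC)CC=C(C)C | starting material
19 | 8-[(tert-butyldimethylsilyl)oxy]-2,2-dimethyl-5-(3-methylbut-2-en-1-yl)-2H-chromene-6-carbaldehyde | O=Cc1cc(O[Si](C)(C)C(C)(C)C)c2c(c1CC=C(C)C)C=CC(C)(C)O2 | intermediate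
20 | tert-butyl{[6-ethenyl-2,2-dimethyl-5-(3-methylbut-2-en-1-yl)-2H-chromen-8-yl]oxy}dimethylsilane | C=Cc1cc(O[Si](C)(C)C(C)(C)C)c2c(c1CC=C(C)C)C=CC(C)(C)O2 | intermediate
21 | o-quinone methide: 3-[(tert-butyldimethylsilyl)oxy]-4-(2-methylbut-3-en-2-yl)-6-methylidenecyclohexa-2,4-dien-1-one (not isolated) | C=CC(C)(C)C1=CC(=C)C(=O)C=C1O[Si](C)(C)C(C)(C)C | intermediate
22 | (2S)-kazinol H bis(tert-butyldimethylsilyl) ether: (2S)-flavan with 7-OTBS and 6-(2-methylbut-3-en-2-yl) on ring A, C2 bearing the 8-OTBS-2,2-dimethyl-5-prenyl-2H-chromen-6-yl group | C=CC(C)(C)c1cc2c(cc1O[Si](C)(C)C(C)(C)C)O[C@H](c1cc(O[Si](C)(C)C(C)(C)C)c3c(c1CC=C(C)C)C=CC(C)(C)O3)CC2 | intermediate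
23 | kazinol H, (2S) | C=CC(C)(C)c1cc2c(cc1O)O[C@H](c1cc(O)c3c(c1CC=C(C)C)C=CC(C)(C)O3)CC2 | target

**Step count**

Total: 13 steps. Longest linear sequence: 8 steps (steps 1–6, 12, 13); the B half contributes 5 steps before the union.

**Steps most likely to fail, with fallbacks**

Step 12. Facial discrimination may be insufficient, because the styrene has no hydrogen-bond contact with the catalyst and ring closure may pass through a free, p-alkoxy-stabilised benzylic cation. The product could also lose enantiopurity by reversible acid ionisation of the O1–C2 bond. Self-condensation of the quinone methide and capture of the cation by the ortho prenyl alkene are further loss channels. A more confined or more acidic chiral acid and a lower temperature are the first adjustments.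

The fallback sets out from 19 and 9 and comes back at 22; it sets C2 by reagent-controlled ketone reduction and stereospecific etherification:
- MeMgBr (THF, −78 °C) should convert 19 into the secondary alcohol 1-[8-(TBSO)-2,2-dimethyl-5-prenyl-2H-chromen-6-yl]ethanol F1.
- Dess–Martin oxidation (NaHCO3, CH2Cl2) should give the methyl ketone F2.
- TMSOTf/Et3N (CH2Cl2, 0 °C) should give the trimethylsilyl enol ether F3.
- Quinone methide 21, released from 9 by an achiral acid (diphenyl phosphate, 4 Å MS), should add F3 (2 equiv; hydrolysed excess is recovered as F2) in the established inverse-demand [4+2] with enol ethers, giving the 2-(trimethylsilyloxy)-2-arylchroman F4.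
- Dilute aqueous acid work-up should open F4 to the 2′-hydroxydihydrochalcone F5.
- Corey–Bakshi–Shibata reduction ((S)-Me-CBS, BH3·SMe2 in excess to allow for the phenol) is expected to give the (R)-carbinol F6.
- Mitsunobu cyclisation (PPh3, DIAD, THF, 0 °C) should close O1–C2 with inversion to give (2S)-22.

Step 3. Migration may go to the wrong ortho carbon (C3). The prenyl group may be lost heterolytically from the ether of an acidic p-formyl phenol. The product phenol may react further at the required temperature, by abnormal Claisen shift or ring closure onto the new alkene.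

The fallback sets out from 1 and comes back at 8; it installs the 1,1-dimethylallyl group by cross-coupling:
- Bromination (Br2, AcOH, rt) should give 5-bromo-2,4-dihydroxybenzaldehyde F7.
- MOMCl/NaH (DMF, 0 °C) should give the bis-MOM ether F8.
- γ-Selective Suzuki–Miyaura coupling with prenylboronic acid pinacol ester (Pd/biarylphosphine, aq. K3PO4, THF, 40 °C) should attach the tertiary allyl terminus and give 2,4-bis(methoxymethoxy)-5-(2-methylbut-3-en-2-yl)benzaldehyde F9.
- HCl/MeOH (40 °C) should remove both acetals to give 2,4-dihydroxy-5-(2-methylbut-3-en-2-yl)benzaldehyde F10.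
- TBSCl/imidazole (1.05 equiv, DMF, 0 °C) should silylate the non-chelated 4-OH in preference to the hydrogen-bonded 2-OH and give 8.

Step 10. Oxidative addition and transmetallation may be slow at the doubly ortho-substituted bromide. Coupling through the tertiary terminus of the prenyl–palladium intermediate would give the branched isomer. Protodebromination is a further risk.

The fallback sets out from 17 and comes back at 19:
- Stille coupling with allyltributylstannane (Pd(PPh3)4, DMF, 90 °C), which has no α/γ ambiguity, should give 5-allyl-8-[(tert-butyldimethylsilyl)oxy]-2,2-dimethyl-2H-chromene-6-carbaldehyde F11.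
- Cross-metathesis with 2-methylbut-2-ene (Grubbs II, CH2Cl2, 40 °C) should convert the allyl group into prenyl and give 19. The chromene double bond, a cyclic 1,2-disubstituted alkene next to a quaternary carbon, is expected to stay inert.

**Further compounds**

F1 | step 12 | 1-[8-[(tert-butyldimethylsilyl)oxy]-2,2-dimethyl-5-(3-methylbut-2-en-1-yl)-2H-chromen-6-yl]ethan-1-ol (racemic) | CC(O)c1cc(O[Si](C)(C)C(C)(C)C)c2c(c1CC=C(C)C)C=CC(C)(C)O2
F2 | step 12 | 1-[8-[(tert-butyldimethylsilyl)oxy]-2,2-dimethyl-5-(3-methylbut-2-en-1-yl)-2H-chromen-6-yl]ethan-1-one | CC(=O)c1cc(O[Si](C)(C)C(C)(C)C)c2c(c1CC=C(C)C)C=CC(C)(C)O2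
F3 | step 12 | trimethylsilyl enol ether of F2 | C=C(O[Si](C)(C)C)c1cc(O[Si](C)(C)C(C)(C)C)c2c(c1CC=C(C)C)C=CC(C)(C)O2
F4 | step 12 | 2-(trimethylsilyloxy) analogue of 22 (racemic 2-aryl-2-silyloxychroman) | C=CC(C)(C)c1cc2c(cc1O[Si](C)(C)C(C)(C)C)OC(O[Si](C)(C)C)(c1cc(O[Si](C)(C)C(C)(C)C)c3c(c1CC=C(C)C)C=CC(C)(C)O3)CC2
F5 | step 12 | 2′-hydroxydihydrochalcone: 3-[4-(TBSO)-2-hydroxy-5-(2-methylbut-3-en-2-yl)phenyl]-1-[8-(TBSO)-2,2-dimethyl-5-prenyl-2H-chromen-6-yl]propan-1-one | C=CC(C)(C)c1cc(CCC(=O)c2cc(O[Si](C)(C)C(C)(C)C)c3c(c2CC=C(C)C)C=CC(C)(C)O3)c(O)cc1O[Si](C)(C)C(C)(C)C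
F6 | step 12 | (1R)-carbinol from F5 | C=CC(C)(C)c1cc(CC[C@@H](O)c2cc(O[Si](C)(C)C(C)(C)C)c3c(c2CC=C(C)C)C=CC(C)(C)O3)c(O)cc1O[Si](C)(C)C(C)(C)C
F7 | step 3 | 5-bromo-2,4-dihydroxybenzaldehyde | O=Cc1cc(Br)c(O)cc1O
F8 | step 3 | 5-bromo-2,4-bis(methoxymethoxy)benzaldehyde | O=Cc1cc(Br)c(OCOC)cc1OCOC
F9 | step 3 | 2,4-bis(methoxymethoxy)-5-(2-methylbut-3-en-2-yl)benzaldehyde | C=CC(C)(C)c1cc(C=O)c(OCOC)cc1OCOC
F10 | step 3 | 2,4-dihydroxy-5-(2-methylbut-3-en-2-yl)benzaldehyde | C=CC(C)(C)c1cc(C=O)c(O)cc1O
F11 | step 10 | 5-allyl-8-[(tert-butyldimethylsilyl)oxy]-2,2-dimethyl-2H-chromene-6-carbaldehyde | O=Cc1cc(O[Si](C)(C)C(C)(C)C)c2c(c1CC=C)C=CC(C)(C)O2
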